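I want Q in the flask at the end.

    X → Q (k1 = 0.0589 /s)
    X + G → X.G (k2 = 9.08 /M/s)
    J + Q → J + E (k3 = 115 /M/s)

common to all: G 0.0100 M; J 0.10 mM

| flask | X | remark | time |
|---|---|---|---|
| alpha | 0.10 M | one stirred flow tank at steady state, fed with the mixture as stated, mean residence time 2.0 min |  |
| eta | 0.10 M (fed, over 2.00 min) | a stirred flask in which X is dosed at a steady rate over 2.00 min without added volume, worked up at 2.0 min | 2.0 min |
| theta | 0.10 M | everything together in a closed stirred flask, run for 2.0 min | 2.0 min |

- the set-up with the highest amount of Q at the outlet or at the end, in percent of the X put in ("none" if the first two lie within 2 percentage points) (alpha / eta / theta / none)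
- amount of Q at the outlet or at the end, in percent of the X put in, alpha
- amount of Q at the outlet or at the end, in percent of the X put in, eta
- amount of Q at the outlet or at the end, in percent of the X put in, theta

- the stated concentrations are those of everything mixed, before any reaction; amounts are the same in each set-up
- the feed brings no volume worth counting
- run time (eta): 2.0 min

I reckon in fractions of the X charged. G takes a fraction 0.100, and I count that share as lost to Q, because with G at its charge X falls faster by G than by its own step. J leaves the step that destroys Q as it entered, so Q decays pseudo-first-order with a lifetime of 87.0 s. Dividing the run by that lifetime gives one number: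

N = 2.0 min / 87.0 s = 1.38

This N, the ageing number, counts how many lifetimes of Q the run lasts, and each recipe differs in how much of it its Q lives through:

- theta, Q born at the start, aged through the whole run: 22.6%
- alpha, ages spread about the residence time: 37.8%
- eta, Q born evenly through the dose: 48.8%

One number is not enough for the last points. X needs its own 17.0 s to become Q, which delays Q in theta and raises that figure, while in eta the tail of the dose leaves about 0.141 of the charge as X and lowers it. I commit to the order, since eta stands 11 percentage points above alpha, more than the margin.

The forecast says eta, with 33.4% for alpha, 45.8% for eta and 28% for theta: “Dosing forms Q latest and so leaves the most at the end”.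

The flask gives eta, with 33.4%, 45.8% and 28.0% in the same order.

Eta's lead of 12 points over alpha is a lead at 2.00 min, while 14.1% of the charge is still X. Read at 8.0 min, the same eta flask has aged a further 4.14 lifetimes after its dose, which takes my eta figure down to 0.777%. The flask then holds 1.01% as Q and 89.0% as E.

The numbers were set for the occasion; the rest is arithmetic.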